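The numbers are those of an exercise; the result is computed.

The vessel shows up here as the age of the target at the moment of reading, and the hunch that dosing buys share survives a quick number.

common to all: coupling partner 1.50 equiv; free catalyst 0.44 mol%
- alder: substrate 0.050 M; time 15 min; everything together in a closed stirred flask, run for 15 min
- maple: substrate 0.050 M; a single well-mixed tank run continuously and read at steady state, 45.0 min in it on average
- oak: substrate 0.050 M (fed, over 7.50 min); time 15 min; all but substrate at the start; substrate goes in evenly over 7.50 min, the run ends at 15 min
- ash: substrate 0.050 M; a single well-mixed tank run continuously and read at steady state, 15 min in it on average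

    coupling partner + free catalyst ⇌ catalyst intermediate A (K1 = 9.7 L mol⁻¹, k1 = 42 L mol⁻¹ s⁻¹)
    substrate + catalyst intermediate A ⇌ catalyst intermediate B (K2 = 3.8 L mol⁻¹, k2 = 46 L mol⁻¹ s⁻¹)
    catalyst intermediate B → by-product + catalyst intermediate C (k3 = 2.7 s⁻¹)
    catalyst intermediate C → catalyst intermediate D (k4 = 0.95 s⁻¹)
    catalyst intermediate D → free catalyst + target (k5 = 29 s⁻¹)
    target + free catalyst ⇌ isomer of the product + free catalyst, rate k6*[free catalyst]*[target] forward; the back reaction follows from the equilibrium constant (K6 = 0.63, k6 = 10 L mol⁻¹ s⁻¹)

- the set-up with the highest share of target in all that became target or isomer of the product, at the outlet or at the end ("none" if the first two lie within 2 percentage points) (alder / maple / oak / ash / none)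
- share of target in all that became target or isomer of the product, at the outlet or at the end, alder
- share of target in all that became target or isomer of the product, at the outlet or at the end, maple
- share of target in all that became target or isomer of the product, at the outlet or at the end, oak
- share of target in all that became target or isomer of the product, at the outlet or at the end, ash

- the stated concentrations are those of everything mixed, before any reaction; amounts are the same in each set-up
- the feed brings no volume worth counting
- run time (alder): 15 min

Counting free catalyst and catalyst intermediate A and no other form, step 1 at the start leaves this share of the catalyst free:

free share = 57.9 %

Step 6 has this equilibrium share of target: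

equilibrium share = 61.3 %

At one moment, the exchange of target and isomer of the product is pseudo-first-order in the gap to that share, with free catalyst as its handle:

relaxation time = one over (k6 × free catalyst × (one plus one over K6)) = 5.06 min

This relaxation time of the target, the time in which its gap to equilibrium shrinks by a factor e, is the clock of this reckoning. Binding at the charged coupling partner takes 0.317 s, so step 1 keeps pace with that clock, and I hold the free share steady as a rough assumption.

The drift is that fresh target keeps arriving, so each vessel is a different mix of ages. In a tank, the isomer's part of the product is (one minus equilibrium share) × q/(one plus q), with q the mean stay over the clock. The closed flask is taken with even formation, and oak with formation ramping up over the dose and then level: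

ash: 71.1 %
maple: 65.3 %
alder: 73.7 %
oak: 76.7 %

That puts oak highest, 3 percentage points above alder, against a margin of 2 points.

The forecast names oak too, with 71.1 % for alder, below my figure, 64.9 % for maple, 71.2 % for ash and 75.8 % for oak, on the ground of “Less product and later formation”.

The flask gives 72.4 % for alder, 64.9 % for maple, 71.2 % for ash and 75.8 % for oak, so oak stands highest. Oak at 15.0 min holds 57.1 % of its catalyst free, which makes the clock there 5.13 min. In the neighbouring oak flask at 0.020 M, with the free share 77.5 % at the start, the clock runs to 9.45 min, nearly twice the first. The same age weighting gives 83.7 % there, and that flask ends at 83.6 %.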